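**Retrosynthetic overview**

1. The target consists of ring A, a cyclohexa-2,5-dienone (cyclic β-triketone: C1 carbonyl, C2 acyl-bearing, C3 enol, C4 quaternary with methyl and prenyl, C5 enol, C6 bridge-bearing), joined through one CH2 to C8 of a 2,2-dimethylchromene (benzene ring B, pyran ring C).
2. Two bonds are disconnected together: the CH2–C6 bond (C6 of ring A as nucleophile, an ortho-quinone methide of the chromene half as electrophile) and the C1–C6 bond of ring A (retro-Claisen), which leads to an acyclic methyl 2-acyl-3,5-dioxohexanoate.
3. Enabling feature: the C1–C6 bond of ring A is the acyl–enol carbon bond of a β-triketone, so it can be made by an intramolecular Claisen (Dieckmann) condensation. The quaternary C4 has no hydrogen, so the C5 ketone of the open chain enolises only toward C6 and the chain cannot aromatise. C6 remains nucleophilic after closure and takes up the quinone methide in the same flask.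
4. The C4 stereocentre is set first, by auxiliary-controlled prenylation of methyl 2-methylacetoacetate. It has no α-hydrogen and its two ring neighbours stay different in every tautomer, so it cannot epimerise later.
5. Ring order: ring B is bought (phloroglucinol), ring C is closed by Knoevenagel condensation and oxa-6π electrocyclisation, and ring A is closed last, in the key step.

Key step: step 9

Assumption: in step 2 the toluene/HMPA variant of the lithio-enamine alkylation is taken to deliver the R configuration. The facial sense of this reaction type reverses when the lithium ligand is changed to THF, so the ligand would be switched (or the L-valine auxiliary used instead) if the sense proves opposite.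

**Route**

Step 1
Reactants: 1 methyl 2-methyl-3-oxobutanoate; 2 D-valine tert-butyl ester
Product: 3 methyl (2Z)-3-{[(2R)-1-tert-butoxy-3-methyl-1-oxobutan-2-yl]amino}-2-methylbut-2-enoate
Conditions: BF3·OEt2 (cat.), benzene, reflux, Dean–Stark
Reagents that add atoms: none
Why: Condensation of the ketone of a β-keto ester with a primary amine under water removal should give the hydrogen-bonded Z-enamino ester (vinylogous carbamate formation); the α-carbon becomes sp2, so its configuration in 1 is irrelevant, and the valine centre is untouched.

Step 2
Reactants: 3 enamino ester; 4 1-bromo-3-methylbut-2-ene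
Product: 6 methyl (2R)-2-acetyl-2,5-dimethylhex-4-enoate, via alkylated ketimine 5 (not isolated)
Conditions: LiN(iPr)2 (1.1 equiv), toluene, −78 °C; HMPA (2 equiv), then 4, −78 to −55 °C; 1 M aq. citric acid, 0 °C
Reagents that add atoms: water, O
Why: Deprotonation should give a lithium aza-enolate held in a rigid chelate by the enamine nitrogen and the valine ester carbonyl, and in toluene/HMPA the prenyl bromide alkylates the α-carbon from its Re face (auxiliary-controlled asymmetric alkylation of the chiral enamine of an α-alkyl β-keto ester, SN2 at the primary allylic carbon), setting the quaternary centre as R; mild aqueous acid then hydrolyses the ketimine and returns the auxiliary.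

Step 3
Reactants: 6 methyl (2R)-2-acetyl-2,5-dimethylhex-4-enoate
Product: 7 lithium (2R)-2-acetyl-2,5-dimethylhex-4-enoate
Conditions: LiOH·H2O (1.0 equiv), THF/H2O, 0 °C to rt; ether wash, lyophilisation
Reagents that add atoms: lithium hydroxide, [Li+].[OH-]
Why: Saponification with one equivalent of dilute hydroxide at low temperature (the ketonic-hydrolysis mode of acetoacetic esters) should be preferred over retro-Claisen cleavage; the product is kept as its salt because the free β-keto acid would decarboxylate, and the quaternary centre has no α-hydrogen and cannot epimerise.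

Step 4
Reactants: 7 lithium (2R)-2-acetyl-2,5-dimethylhex-4-enoate; 8 methyl 4-methyl-3-oxopentanoate
Product: 10 methyl (4R)-4-methyl-4-(3-methylbut-2-en-1-yl)-2-(2-methylpropanoyl)-3,5-dioxohexanoate, via acid chloride 9 (not isolated)
Conditions: 7, (COCl)2 (1.05 equiv), DMF (cat.), CH2Cl2, 0 °C; then added to 8, MgCl2 (1.1 equiv), pyridine (2.2 equiv), CH2Cl2, 0 °C to rt; cold 1 M HCl
Reagents that add atoms: oxalyl chloride, O=C(Cl)C(Cl)=O (supplies only the chlorine of intermediate 9)
Why: The carboxylate should give the acid chloride without free HCl (no ketene or enolisation is possible at the fully substituted α-carbon), and this C-acylates the magnesium chelate of the β-keto ester (soft-enolisation C-acylation of a 1,3-dicarbonyl compound), the chelate directing attack to carbon and holding the acidic product as an inert enolate; the stereocentre is not involved.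

Step 5
Reactants: 11 benzene-1,3,5-triol (phloroglucinol); 12 2-methylpropanoyl chloride
Product: 13 2-methyl-1-(2,4,6-trihydroxyphenyl)propan-1-one
Conditions: AlCl3 (3.5 equiv), nitrobenzene/CH2Cl2, rt to 45 °C; aq. HCl
Reagents that add atoms: none
Why: Friedel–Crafts acylation of the electron-rich triol; the aluminium-complexed aryl ketone is deactivated, so acylation should stop at the mono-ketone.

Step 6
Reactants: 13 2-methyl-1-(2,4,6-trihydroxyphenyl)propan-1-one; 14 3-methylbut-2-enal
Product: 16 1-(5,7-dihydroxy-2,2-dimethyl-2H-chromen-6-yl)-2-methylpropan-1-one, via dienone 15 (not isolated)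
Conditions: 14 (1.05 equiv), ethylenediammonium diacetate (10 mol %), toluene, 90 °C
Reagents that add atoms: none
Why: Knoevenagel-type condensation at a free ring carbon gives the dienone, whose oxa-6π electrocyclisation closes ring C; closure through the non-chelated hydroxyl para to the acyl group should give the 6-acyl-5,7-dihydroxy isomer, and one equivalent of aldehyde limits a second annulation.

Step 7
Reactants: 16 1-(5,7-dihydroxy-2,2-dimethyl-2H-chromen-6-yl)-2-methylpropan-1-one
Product: 17 1-{8-[(dimethylamino)methyl]-5,7-dihydroxy-2,2-dimethyl-2H-chromen-6-yl}-2-methylpropan-1-one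
Conditions: N,N-dimethylmethyleneiminium iodide (1.1 equiv), Et3N (1.1 equiv), CH2Cl2, 0 °C to rt
Reagents that add atoms: N,N-dimethylmethyleneiminium iodide, C=[N+](C)C.[I-]
Why: Mannich aminomethylation by the preformed iminium ion can occur only at C8, the single unsubstituted carbon of ring B.

Step 8
Reactants: 17 Mannich base
Product: 18 1-[5,7-dihydroxy-2,2-dimethyl-6-(2-methylpropanoyl)-2H-chromen-8-yl]-N,N,N-trimethylmethanaminium iodide
Conditions: MeI (5 equiv), acetone, 0 °C to rt, dark; filtration
Reagents that add atoms: iodomethane, CI
Why: Menshutkin quaternisation of the tertiary benzylic amine; without added base the chelated phenols should not be methylated, and the salt precipitates with a trimethylammonium leaving group ready for base-triggered quinone methide release.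

Step 9
Reactants: 10 methyl (4R)-4-methyl-4-(3-methylbut-2-en-1-yl)-2-(2-methylpropanoyl)-3,5-dioxohexanoate; 18 trimethylammonium iodide
Product: 21 (4R)-6-{[5,7-dihydroxy-2,2-dimethyl-6-(2-methylpropanoyl)-2H-chromen-8-yl]methyl}-3,5-dihydroxy-4-methyl-4-(3-methylbut-2-en-1-yl)-2-(2-methylpropanoyl)cyclohexa-2,5-dien-1-one, via cyclic triketone dienolate 19 (not isolated), via ortho-quinone methide 20 (not isolated)
Conditions: LiN(SiMe3)2 (2.2 equiv), THF, −78 to 0 °C; then LiN(SiMe3)2 (1.0 equiv) and 18 (1.0 equiv, in DMF), −40 °C to rt; cold 1 M HCl
Reagents that add atoms: none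
Why: Two equivalents of amide base remove the tricarbonyl C2–H and then a proton of the acetyl methyl group (the only enolisable position of that ketone, its other α-carbon being the quaternary centre); the methyl ketone enolate attacks the ester carbonyl in a 6-exo-trig (enolexo) closure and loss of methoxide gives ring A as dienolate 19, an intramolecular Claisen (Dieckmann) condensation of the kind by which 3,5-dioxoalkanoates close to cyclohexane-1,3,5-triones and acylphloroglucinols. The selectivity needed is Claisen closure on the ester and not the equally six-membered aldol closure on the isobutyryl ketone: in the lithium chelate the two ketone oxygens carry the enolate and the ester is the unchelated, most electrophilic carbonyl, and under aprotic conditions an aldolate cannot dehydrate and reverts, whereas methoxide loss followed by deprotonation of the product is irreversible. Added 18 is then deprotonated at a phenol and loses trimethylamine to give ortho-quinone methide 20, which should be captured at once by the dienolate at the only hydrogen-bearing ring carbon (C6 of ring A, the carbon that has just formed the new bond), following the known alkylation of cyclic β-triketones by quinone methides released from 2-hydroxybenzylammonium salts; C2 is blocked by its acyl group and one equivalent of 18 limits a second alkylation. No stereocentre is formed: the quaternary C4 is a spectator without α-hydrogen and keeps the R configuration set in step 2.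

**Compound list**

1 | methyl 2-methyl-3-oxobutanoate | CC(=O)C(C)C(=O)OC | starting material
2 | D-valine tert-butyl ester, tert-butyl (2R)-2-amino-3-methylbutanoate | CC(C)[C@@H](N)C(=O)OC(C)(C)C | starting material
3 | methyl (2Z)-3-{[(2R)-1-tert-butoxy-3-methyl-1-oxobutan-2-yl]amino}-2-methylbut-2-enoate | COC(=O)/C(C)=C(C)\N[C@H](C(C)C)C(=O)OC(C)(C)C | intermediate
4 | 1-bromo-3-methylbut-2-ene | CC(C)=CCBr | starting material
5 | ketimine of 6 with D-valine tert-butyl ester, (2R) at the quaternary carbon and (2R) in the valine part | CC(C)=CC[C@](C)(C(C)=N[C@H](C(C)C)C(=O)OC(C)(C)C)C(=O)OC | intermediate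
6 | methyl (2R)-2-acetyl-2,5-dimethylhex-4-enoate | CC(C)=CC[C@](C)(C(C)=O)C(=O)OC | intermediate
7 | lithium (2R)-2-acetyl-2,5-dimethylhex-4-enoate | CC(C)=CC[C@](C)(C(C)=O)C(=O)[O-].[Li+] | intermediate
8 | methyl 4-methyl-3-oxopentanoate | CC(C)C(=O)CC(=O)OC | starting material
9 | (2R)-2-acetyl-2,5-dimethylhex-4-enoyl chloride | CC(C)=CC[C@](C)(C(C)=O)C(Cl)=O | intermediate
10 | methyl (4R)-4-methyl-4-(3-methylbut-2-en-1-yl)-2-(2-methylpropanoyl)-3,5-dioxohexanoate (C2 enolised, configuration there not defined) | CC(C)=CC[C@](C)(C(C)=O)C(=O)C(C(=O)C(C)C)C(=O)OC | intermediate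
11 | benzene-1,3,5-triol | Oc1cc(O)cc(O)c1 | starting material
12 | 2-methylpropanoyl chloride | CC(C)C(Cl)=O | starting material
13 | 2-methyl-1-(2,4,6-trihydroxyphenyl)propan-1-one | CC(C)C(=O)c1c(O)cc(O)cc1O | intermediate
14 | 3-methylbut-2-enal | CC(C)=CC=O | starting material
15 | 3,5-dihydroxy-2-(3-methylbut-2-en-1-ylidene)-4-(2-methylpropanoyl)cyclohexa-3,5-dien-1-one | CC(C)C(=O)C1=C(O)C(=CC=C(C)C)C(=O)C=C1O | intermediate
16 | 1-(5,7-dihydroxy-2,2-dimethyl-2H-chromen-6-yl)-2-methylpropan-1-one | CC(C)C(=O)c1c(O)cc2OC(C)(C)C=Cc2c1O | intermediate
17 | 1-{8-[(dimethylamino)methyl]-5,7-dihydroxy-2,2-dimethyl-2H-chromen-6-yl}-2-methylpropan-1-one | CC(C)C(=O)c1c(O)c(CN(C)C)c2OC(C)(C)C=Cc2c1O | intermediate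
18 | 1-[5,7-dihydroxy-2,2-dimethyl-6-(2-methylpropanoyl)-2H-chromen-8-yl]-N,N,N-trimethylmethanaminium iodide | CC(C)C(=O)c1c(O)c(C[N+](C)(C)C)c2OC(C)(C)C=Cc2c1O.[I-] | intermediate
19 | (4R)-3,5-dihydroxy-4-methyl-4-(3-methylbut-2-en-1-yl)-2-(2-methylpropanoyl)cyclohexa-2,5-dien-1-one (present in the flask as its dilithium dienolate) | CC(C)=CC[C@]1(C)C(O)=CC(=O)C(C(=O)C(C)C)=C1O | intermediate
20 | 5-hydroxy-2,2-dimethyl-8-methylidene-6-(2-methylpropanoyl)-2H-chromen-7(8H)-one | C=C1C(=O)C(C(=O)C(C)C)=C(O)C2=C1OC(C)(C)C=C2 | intermediate
21 | (4R)-6-{[5,7-dihydroxy-2,2-dimethyl-6-(2-methylpropanoyl)-2H-chromen-8-yl]methyl}-3,5-dihydroxy-4-methyl-4-(3-methylbut-2-en-1-yl)-2-(2-methylpropanoyl)cyclohexa-2,5-dien-1-one | CC(C)=CC[C@]1(C)C(O)=C(Cc2c(O)c(C(=O)C(C)C)c(O)c3c2OC(C)(C)C=C3)C(=O)C(C(=O)C(C)C)=C1O | target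

**Step count and risks**

Total step count: 9. Longest linear sequence: 5 steps (steps 1, 2, 3, 4, 9; the chromene branch, steps 5 to 8 and 9, is equally long).

Steps most likely to fail:

1. Step 9. The ring closure may be diverted into aldol-type attack on the isobutyryl carbonyl, or liberated methoxide may cleave the non-enolisable 1,3-diketone (retro-Claisen). In the second stage the quinone methide may oligomerise or be captured by methanol, or the basic medium may scramble the methylene bridge by retro-Michael cleavage into symmetrical dimers. The fallback separates the two events and reverses the polarity of the union. It sets out from 10: the Claisen closure alone (LiN(SiMe3)2, THF, −78 to 0 °C, acidic work-up) should give 19, now isolated. Compound 19 is aminomethylated at its free ring carbon with N,N-dimethylmethyleneiminium iodide and Et3N to the Mannich base (4R)-6-[(dimethylamino)methyl]-3,5-dihydroxy-4-methyl-4-(3-methylbut-2-en-1-yl)-2-(2-methylpropanoyl)cyclohexa-2,5-dien-1-one F1. Warming F1 with chromene 16 (toluene, 80 °C) should expel dimethylamine to give the exocyclic enone of ring A, which alkylates C8 of 16 in a Friedel–Crafts-type Michael addition and rejoins the route at 21; steps 7 and 8 are then not needed.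

2. Step 4. The β-keto acyl donor may decarboxylate or hydrolyse during activation, and acylation at the neopentyl-type carbonyl may be slow enough for O-acylation of the diacylmethane to take over. The fallback forms the same tricarbonyl unit through a small nucleophile and a later acylation. It sets out from 7: cold acidification gives (2R)-2-acetyl-2,5-dimethylhex-4-enoic acid F2, which is converted at 0 °C with 1,1'-carbonyldiimidazole into the imidazolide (2R)-2-acetyl-1-(1H-imidazol-1-yl)-2,5-dimethylhex-4-en-1-one F3. Acylation of the magnesium salt of potassium methyl malonate (MgCl2, Et3N, MeCN) with F3, followed by decarboxylation on work-up, should give methyl (4R)-4-methyl-4-(3-methylbut-2-en-1-yl)-3,5-dioxohexanoate F4. F4 must not meet strong base, because its own Claisen closure would give an achiral trione and erase the stereocentre. C-Acylation of F4 with 12 under MgCl2/pyridine rejoins the route at 10.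

3. Step 2. The acyclic lithio-enamine may lose chelate control and give poor facial discrimination, or the prenyl electrophile may react at nitrogen or in the SN2′ sense. The fallback replaces auxiliary control by enzymatic differentiation of enantiotopic ester groups. It sets out from 4: alkylation of commercial dimethyl 2-methylpropanedioate (NaH, THF) gives dimethyl 2-methyl-2-(3-methylbut-2-en-1-yl)propanedioate F5. Hydrolysis of one enantiotopic ester with pig liver esterase (or a screened hydrolase selected for this sense; pH 7.5, then acidification) should give (2R)-2-(methoxycarbonyl)-2,5-dimethylhex-4-enoic acid F6. Neutral chlorination with 1-chloro-N,N,2-trimethylprop-1-en-1-amine gives methyl (2S)-2-(chlorocarbonyl)-2,5-dimethylhex-4-enoate F7 (same spatial arrangement; the descriptor changes with the priorities). Acylation of MeMgBr with F7 (Fe(acac)3 cat., THF, −78 °C) rejoins the route at 6.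

Further compounds
F1 | step 9 | (4R)-6-[(dimethylamino)methyl]-3,5-dihydroxy-4-methyl-4-(3-methylbut-2-en-1-yl)-2-(2-methylpropanoyl)cyclohexa-2,5-dien-1-one | CC(C)=CC[C@]1(C)C(O)=C(CN(C)C)C(=O)C(C(=O)C(C)C)=C1O
F2 | step 4 | (2R)-2-acetyl-2,5-dimethylhex-4-enoic acid | CC(C)=CC[C@](C)(C(C)=O)C(=O)O
F3 | step 4 | (2R)-2-acetyl-1-(1H-imidazol-1-yl)-2,5-dimethylhex-4-en-1-one | CC(C)=CC[C@](C)(C(C)=O)C(=O)n1ccnc1
F4 | step 4 | methyl (4R)-4-methyl-4-(3-methylbut-2-en-1-yl)-3,5-dioxohexanoate | CC(C)=CC[C@](C)(C(C)=O)C(=O)CC(=O)OC
F5 | step 2 | dimethyl 2-methyl-2-(3-methylbut-2-en-1-yl)propanedioate | COC(=O)C(C)(CC=C(C)C)C(=O)OC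
F6 | step 2 | (2R)-2-(methoxycarbonyl)-2,5-dimethylhex-4-enoic acid | CC(C)=CC[C@](C)(C(=O)O)C(=O)OC
F7 | step 2 | methyl (2S)-2-(chlorocarbonyl)-2,5-dimethylhex-4-enoate | CC(C)=CC[C@](C)(C(Cl)=O)C(=O)OC
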